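**Plan**

Numbering: the six-membered carbocycle is C1 (ketone), C2 (N-bearing), C3, C4 (tertiary carbinol), C5 (secondary carbinol), C6; C7–C13 is the trienamide chain on C4; primed numbers are the dienamide chain on N.
Enabling feature: the cis C4(OH)–C5(OH) pair with the carbon substituent C7 on C4 is the ipso,ortho-cis-diol of benzoic acid (carboxyl carbon = C7; the other arene carbons = C6, C1, C2, C3). The carbocycle is therefore never closed; it is the arene ring, dearomatised enzymatically.
Retrosynthetic cuts: C8–C9 (Stille), C7=C8 (Takai), C2–N (copper-catalysed amidation), C1=O and C6–H (allylic oxidation, diimide), C4–O/C5–O (dioxygenase). In the side chains: C13–N amide, C11=C12 (Wittig), C2'=C3' (HWE), C4'=C5' (Wittig), C7'–C8' (Grignard coupling).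
Forward order: benzoic acid → cis-diol acid → acetonide, C7 alcohol, silyl ether → C6=C1 reduced → C1 ketone → C2 iodide → C2 amide → C7 aldehyde → (E)-iodoalkene → diol released → triene completed by Stille coupling in the last step.
Stereochemistry: C4 and C5 (4S,5R, cis) come from the enzyme; C6' (R) comes from (S)-3-bromo-2-methylpropan-1-ol; every E-alkene comes from stabilised-ylide olefination, Takai olefination, hydrostannation or stereoretentive coupling.

Key step: step 1

Remark: the B9 mutant is assumed to accumulate the (1S,2R)-diol acid because it lacks the diol dehydrogenase; the (S)-bromo alcohol of the Roche-ester family is taken as a commercial chiral-pool material.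

**Route**

Step 1
Reactants: 1 benzoic acid; 2 dioxygen
Product: 3 (1S,2R)-1,2-dihydroxycyclohexa-3,5-diene-1-carboxylic acid
Conditions: whole cells of Ralstonia eutropha B9 (benzoate 1,2-dioxygenase active, diol dehydrogenase absent), mineral salts medium, D-fructose, substrate fed as sodium benzoate (PhCO2Na), air, pH 7, 30 °C; then cells removed, pH 3, EtOAc extraction
Reagents that add atoms: none
Why: The Rieske-type non-haem iron benzoate 1,2-dioxygenase binds benzoate through its carboxylate, activates O2 at the mononuclear iron with two electrons from cellular NADH and transfers both oxygen atoms suprafacially to the ipso and ortho carbons, which forms the C4–O and C5–O bonds and removes the aromaticity; this is the known microbial arene cis-dihydroxylation in its ipso,ortho mode, applied to the native substrate. No ring is closed: the arene ring becomes the cyclohexa-3,5-diene that later is the carbocycle of the target. Both new stereocentres (C4 and C5) are set by the enzyme active site, which presents one enantiotopic ipso/ortho edge of the bound benzoate to the iron-bound oxygen, and the cis relationship follows from delivery of both atoms of one O2 molecule to one face. The step needs ipso,ortho rather than ortho,meta regioselectivity, a single enantiomer and survival of the diol; the first two are secured by carboxylate anchoring in this enzyme and the last by the missing dehydrogenase, so the diol is excreted instead of being rearomatised. The carboxyl carbon is kept as C7 and the four untouched arene carbons become C6, C1, C2 and C3.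

Step 2
Reactants: 3 (1S,2R)-1,2-dihydroxycyclohexa-3,5-diene-1-carboxylic acid
Product: 4 (3aS,7aR)-2,2-dimethyl-3a,7a-dihydro-1,3-benzodioxole-3a-carboxylic acid
Conditions: 2,2-dimethoxypropane, TsOH·H2O (cat.), acetone, 0 °C, short time; Et3N quench
Reagents that add atoms: 2,2-dimethoxypropane, COC(C)(C)OC
Why: Acid-catalysed acetalisation (transketalisation) of the cis-diol gives the cis-fused dioxolane; brief, cold exposure to catalytic acid is meant to outrun dehydrative rearomatisation, and no stereocentre is touched.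

Step 3
Reactants: 4 (3aS,7aR)-2,2-dimethyl-3a,7a-dihydro-1,3-benzodioxole-3a-carboxylic acid
Product: 5 [(3aR,7aR)-2,2-dimethyl-3a,7a-dihydro-1,3-benzodioxol-3a-yl]methanol
Conditions: LiAlH4, THF, 0 °C → rt; aqueous NaOH work-up
Reagents that add atoms: none
Why: Lithium aluminium hydride reduction of the carboxylic acid gives the primary C7 alcohol and leaves the conjugated diene and the acetonide untouched; the diene should be used promptly because such dienes dimerise by Diels–Alder reaction on storage.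

Step 4
Reactants: 5 [(3aR,7aR)-2,2-dimethyl-3a,7a-dihydro-1,3-benzodioxol-3a-yl]methanol
Product: 6 tert-butyl{[(3aR,7aR)-2,2-dimethyl-3a,7a-dihydro-1,3-benzodioxol-3a-yl]methoxy}dimethylsilane
Conditions: TBSCl, imidazole, DMAP (cat.), DMF, rt
Reagents that add atoms: tert-butyldimethylsilyl chloride, CC(C)(C)[Si](C)(C)Cl
Why: Imidazole-promoted silyl ether formation masks the neopentyl C7 hydroxyl for the oxidative steps and adds bulk at C4 that helps to shield the neighbouring C2=C3 alkene.

Step 5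
Reactants: 6 tert-butyl{[(3aR,7aR)-2,2-dimethyl-3a,7a-dihydro-1,3-benzodioxol-3a-yl]methoxy}dimethylsilane
Product: 7 tert-butyl{[(3aR,7aR)-2,2-dimethyl-3a,6,7,7a-tetrahydro-1,3-benzodioxol-3a-yl]methoxy}dimethylsilane
Conditions: dipotassium azodicarboxylate (KO2CN=NCO2K), AcOH, MeOH, 0 °C, stopped at mono-reduction
Reagents that add atoms: none
Why: Diimide reduction (concerted syn transfer of two hydrogens from HN=NH) is faster for a conjugated cyclohexadiene than for the isolated cyclohexene it produces and is sensitive to hindrance, so it should saturate C6=C1 next to the secondary C5 and spare C2=C3, which is flanked by the fully substituted C4; no stereocentre is formed.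

Step 6
Reactants: 7 tert-butyl{[(3aR,7aR)-2,2-dimethyl-3a,6,7,7a-tetrahydro-1,3-benzodioxol-3a-yl]methoxy}dimethylsilane
Product: 8 (3aR,7aR)-7a-({[tert-butyl(dimethyl)silyl]oxy}methyl)-2,2-dimethyl-3a,7a-dihydro-1,3-benzodioxol-5(4H)-one
Conditions: Mn(OAc)3·2H2O (cat.), t-BuOOH (in decane), 3 Å MS, EtOAc, rt
Reagents that add atoms: tert-butyl hydroperoxide, CC(C)(C)OO
Why: Radical allylic C–H oxidation with tert-butyl hydroperoxide (manganese-catalysed peroxyl-radical chain via an allylic peroxide) can only start at C1, the sole allylic C–H position because C4 is quaternary, and oxygen uptake at the unhindered C1 end of the allyl radical rather than at neopentyl C3 should give the C1 enone.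

Step 7
Reactants: 8 (3aR,7aR)-7a-({[tert-butyl(dimethyl)silyl]oxy}methyl)-2,2-dimethyl-3a,7a-dihydro-1,3-benzodioxol-5(4H)-one
Product: 9 (3aR,7aR)-7a-({[tert-butyl(dimethyl)silyl]oxy}methyl)-6-iodo-2,2-dimethyl-3a,7a-dihydro-1,3-benzodioxol-5(4H)-one
Conditions: I2, pyridine, CH2Cl2, 0 °C → rt
Reagents that add atoms: iodine, II
Why: α-Iodination of an enone by the iodine–pyridine method (conjugate addition of pyridine at C3, iodination of the enolate at C2, elimination of pyridine, a Baylis–Hillman-type sequence) is reliable for γ,γ-disubstituted cyclohexenones.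

Step 8
Reactants: 10 (S)-3-bromo-2-methylpropan-1-ol
Product: 11 (R)-2-methylhexan-1-ol
Conditions: n-PrMgBr (3 equiv), Li2CuCl4 (cat.), THF, −20 °C → rt
Reagents that add atoms: propylmagnesium bromide, CCC[Mg]Br
Why: Copper-catalysed alkyl–alkyl cross-coupling of a Grignard reagent with a primary bromide (Kochi-type coupling), the first equivalent being used to form the magnesium alkoxide, builds the butyl chain without touching the stereocentre that becomes C6'.

Step 9
Reactants: 11 (R)-2-methylhexan-1-ol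
Product: 13 (2E,4R)-2,4-dimethyloct-2-enal, via (R)-2-methylhexanal 12 (not isolated)
Conditions: TEMPO (cat.), PhI(OAc)2, CH2Cl2, rt; then Ph3P=C(Me)CHO, toluene, 90 °C
Reagents that add atoms: 2-(triphenylphosphoranylidene)propanal, CC(C=O)=P(c1ccccc1)(c1ccccc1)c1ccccc1
Why: Oxoammonium (TEMPO) oxidation gives the configurationally labile α-branched aldehyde under non-basic conditions, and its Wittig reaction with the stabilised formyl ylide in the same flask should give the (E)-trisubstituted C4'=C5' enal.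

Step 10
Reactants: 13 (2E,4R)-2,4-dimethyloct-2-enal
Product: 14 (2E,4E,6R)-4,6-dimethyldeca-2,4-dienamide
Conditions: (EtO)2P(O)CH2CONH2, NaH, THF, 0 °C → rt
Reagents that add atoms: diethyl (2-amino-2-oxoethyl)phosphonate, CCOP(=O)(CC(N)=O)OCC
Why: Horner–Wadsworth–Emmons olefination with the carbamoylmethyl phosphonate anion gives the (E)-disubstituted C2'=C3' alkene and installs the primary amide directly.

Step 11
Reactants: 9 (3aR,7aR)-7a-({[tert-butyl(dimethyl)silyl]oxy}methyl)-6-iodo-2,2-dimethyl-3a,7a-dihydro-1,3-benzodioxol-5(4H)-one; 14 (2E,4E,6R)-4,6-dimethyldeca-2,4-dienamide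
Product: 15 (2E,4E,6R)-N-[(3aR,7aR)-7a-({[tert-butyl(dimethyl)silyl]oxy}methyl)-2,2-dimethyl-5-oxo-3a,4,5,7a-tetrahydro-1,3-benzodioxol-6-yl]-4,6-dimethyldeca-2,4-dienamide
Conditions: CuI (cat.), N,N′-dimethylethylenediamine, Cs2CO3, THF, 60 °C
Reagents that add atoms: none
Why: Copper-catalysed N-vinylation of a primary amide with a vinyl iodide (Goldberg-type amidation with a diamine ligand) applies to α-iodoenones, which are activated vinyl iodides, and forms the C2–N bond without moving the alkene; the mild carbonate base is chosen to avoid β-elimination of the C5 oxygen.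

Step 12
Reactants: 15 (2E,4E,6R)-N-[(3aR,7aR)-7a-({[tert-butyl(dimethyl)silyl]oxy}methyl)-2,2-dimethyl-5-oxo-3a,4,5,7a-tetrahydro-1,3-benzodioxol-6-yl]-4,6-dimethyldeca-2,4-dienamide
Product: 16 (2E,4E,6R)-N-[(3aR,7aR)-7a-(hydroxymethyl)-2,2-dimethyl-5-oxo-3a,4,5,7a-tetrahydro-1,3-benzodioxol-6-yl]-4,6-dimethyldeca-2,4-dienamide
Conditions: HF·pyridine, pyridine, THF, 0 °C → rt
Reagents that add atoms: none
Why: Fluoride-mediated silyl ether cleavage with buffered HF·pyridine frees the C7 hydroxyl without disturbing the acetonide or the base-sensitive β-alkoxy ketone.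

Step 13
Reactants: 16 (2E,4E,6R)-N-[(3aR,7aR)-7a-(hydroxymethyl)-2,2-dimethyl-5-oxo-3a,4,5,7a-tetrahydro-1,3-benzodioxol-6-yl]-4,6-dimethyldeca-2,4-dienamide
Product: 17 (2E,4E,6R)-N-[(3aR,7aS)-7a-formyl-2,2-dimethyl-5-oxo-3a,4,5,7a-tetrahydro-1,3-benzodioxol-6-yl]-4,6-dimethyldeca-2,4-dienamide
Conditions: Dess–Martin periodinane, CH2Cl2, 0 °C → rt
Reagents that add atoms: none
Why: Dess–Martin oxidation converts the neopentyl primary alcohol into the non-enolisable C7 aldehyde under neutral conditions that tolerate the amido-enone and the acetonide.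

Step 14
Reactants: 17 (2E,4E,6R)-N-[(3aR,7aS)-7a-formyl-2,2-dimethyl-5-oxo-3a,4,5,7a-tetrahydro-1,3-benzodioxol-6-yl]-4,6-dimethyldeca-2,4-dienamide
Product: 18 (2E,4E,6R)-N-{(3aR,7aR)-7a-[(E)-2-iodoethenyl]-2,2-dimethyl-5-oxo-3a,4,5,7a-tetrahydro-1,3-benzodioxol-6-yl}-4,6-dimethyldeca-2,4-dienamide
Conditions: CrCl2, CHI3, THF/1,4-dioxane, 0 °C → rt, dark
Reagents that add atoms: iodoform, IC(I)I
Why: Takai olefination (an iodo-substituted gem-dichromium species from CHI3 and CrCl2 adds to the aldehyde and eliminates anti) should convert the aldehyde, far more reactive than the conjugated ring ketone, into the (E)-iodoalkene C7=C8.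

Step 15
Reactants: 18 (2E,4E,6R)-N-{(3aR,7aR)-7a-[(E)-2-iodoethenyl]-2,2-dimethyl-5-oxo-3a,4,5,7a-tetrahydro-1,3-benzodioxol-6-yl}-4,6-dimethyldeca-2,4-dienamide
Product: 19 (2E,4E,6R)-N-{(3R,4R)-3,4-dihydroxy-3-[(E)-2-iodoethenyl]-6-oxocyclohex-1-en-1-yl}-4,6-dimethyldeca-2,4-dienamide
Conditions: TFA/H2O, CH2Cl2, 0 °C
Reagents that add atoms: none
Why: Acid-catalysed hydrolysis of the isopropylidene acetal releases the diol by cleavage of the acetal C–O bonds only, so C4 and C5 keep their configuration, and ionisation at C4 is disfavoured by the electron-poor enone on one side and the inductively withdrawing iodoalkene and C5 oxygen on the other.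

Step 16
Reactants: 20 prop-2-yn-1-ol
Product: 21 (E)-3-(tributylstannyl)prop-2-en-1-ol
Conditions: Bu3SnH, AIBN (cat.), neat, 80 °C; chromatography
Reagents that add atoms: tributyltin hydride, CCCC[SnH](CCCC)CCCC
Why: Radical hydrostannation of a terminal alkyne (stannyl radical addition at the terminus, with reversible addition–elimination equilibrating towards the more stable isomer) gives mainly the (E)-β-vinylstannane, separable from minor isomers.

Step 17
Reactants: 21 (E)-3-(tributylstannyl)prop-2-en-1-ol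
Product: 23 ethyl (2E,4E)-5-(tributylstannyl)penta-2,4-dienoate, via (E)-3-(tributylstannyl)prop-2-enal 22 (not isolated)
Conditions: MnO2, Ph3P=CHCO2Et, CH2Cl2, rt
Reagents that add atoms: ethyl (triphenylphosphoranylidene)acetate, CCOC(=O)C=P(c1ccccc1)(c1ccccc1)c1ccccc1
Why: Tandem oxidation–Wittig: MnO2 oxidises the allylic alcohol to the sensitive stannyl enal, which is trapped in situ by the stabilised ylide to give the (2E,4E)-dienoate, the new C11=C12 alkene being E by stabilised-ylide control.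

Step 18
Reactants: 23 ethyl (2E,4E)-5-(tributylstannyl)penta-2,4-dienoate
Product: 24 (2E,4E)-5-(tributylstannyl)penta-2,4-dienoic acid
Conditions: LiOH, THF/MeOH/H2O, rt; then dilute HCl to pH 4, 0 °C
Reagents that add atoms: lithium hydroxide, [Li+].[OH-]
Why: Ester saponification with LiOH followed by cold, careful acidification gives the dienoic acid without protodestannylation.

Step 19
Reactants: 25 cyclopentane-1,3-dione
Product: 26 2-(hydroxyimino)cyclopentane-1,3-dione
Conditions: t-BuONO, HCl (cat.), EtOH, 0 °C → rt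
Reagents that add atoms: tert-butyl nitrite, CC(C)(C)ON=O
Why: Electrophilic nitrosation of the doubly activated C2 methylene of a 1,3-diketone with an alkyl nitrite, followed by tautomerisation to the oxime.

Step 20
Reactants: 26 2-(hydroxyimino)cyclopentane-1,3-dione
Product: 27 2-amino-3-hydroxycyclopent-2-en-1-one hydrochloride
Conditions: H2 (1 atm), Pd/C, HCl (1.1 equiv), MeOH, rt
Reagents that add atoms: hydrogen chloride, Cl
Why: Catalytic hydrogenation of an α-oximino-1,3-dione gives the primary amine, trapped as the hydrochloride of the stable enol tautomer to prevent self-condensation and air oxidation.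

Step 21
Reactants: 24 (2E,4E)-5-(tributylstannyl)penta-2,4-dienoic acid; 27 2-amino-3-hydroxycyclopent-2-en-1-one hydrochloride
Product: 29 (2E,4E)-N-(2-hydroxy-5-oxocyclopent-1-en-1-yl)-5-(tributylstannyl)penta-2,4-dienamide, via stannyl dienoyl chloride 28 (not isolated)
Conditions: 1-chloro-N,N,2-trimethylprop-1-en-1-amine, CH2Cl2, 0 °C; then 27, Et3N, DMF, 0 °C → rt
Reagents that add atoms: none
Why: Amide formation through the acid chloride made under neutral conditions with the α-chloroenamine (no free HCl, so the vinylstannane survives); the aminoenol is acylated on nitrogen, any enol ester formed first passing its acyl group to the adjacent nitrogen.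

Step 22
Reactants: 19 (2E,4E,6R)-N-{(3R,4R)-3,4-dihydroxy-3-[(E)-2-iodoethenyl]-6-oxocyclohex-1-en-1-yl}-4,6-dimethyldeca-2,4-dienamide; 29 (2E,4E)-N-(2-hydroxy-5-oxocyclopent-1-en-1-yl)-5-(tributylstannyl)penta-2,4-dienamide
Product: 30 (2E,4E,6R)-N-[(3S,4R)-3,4-dihydroxy-3-{(1E,3E,5E)-7-[(2-hydroxy-5-oxocyclopent-1-en-1-yl)amino]-7-oxohepta-1,3,5-trien-1-yl}-6-oxocyclohex-1-en-1-yl]-4,6-dimethyldeca-2,4-dienamide (CNP0284264.2)
Conditions: PdCl2(MeCN)2 (cat.), DMF, rt, dark
Reagents that add atoms: none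
Why: Stille cross-coupling (oxidative addition of zerovalent palladium, formed in situ from the divalent precatalyst, into the C8–I bond, tin-to-palladium transmetalation, reductive elimination) joins C8 to C9 with retention of both alkene geometries under neutral conditions that tolerate the free diol, the acidic enol and both amides.

**Compound list**

1 | benzoic acid | OC(=O)c1ccccc1 | starting material
2 | dioxygen | O=O | starting material
3 | (1S,2R)-1,2-dihydroxycyclohexa-3,5-diene-1-carboxylic acid | C1=C[C@@](O)(C(=O)O)[C@H](O)C=C1 | intermediate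
4 | (3aS,7aR)-2,2-dimethyl-3a,7a-dihydro-1,3-benzodioxole-3a-carboxylic acid | C1=C[C@@]2(C(=O)O)[C@H](OC(C)(C)O2)C=C1 | intermediate
5 | [(3aR,7aR)-2,2-dimethyl-3a,7a-dihydro-1,3-benzodioxol-3a-yl]methanol | C1=C[C@@]2(CO)[C@H](OC(C)(C)O2)C=C1 | intermediate
6 | tert-butyl{[(3aR,7aR)-2,2-dimethyl-3a,7a-dihydro-1,3-benzodioxol-3a-yl]methoxy}dimethylsilane | C1=C[C@@]2(CO[Si](C)(C)C(C)(C)C)[C@H](OC(C)(C)O2)C=C1 | intermediate
7 | tert-butyl{[(3aR,7aR)-2,2-dimethyl-3a,6,7,7a-tetrahydro-1,3-benzodioxol-3a-yl]methoxy}dimethylsilane | C1=C[C@@]2(CO[Si](C)(C)C(C)(C)C)[C@H](OC(C)(C)O2)CC1 | intermediate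
8 | (3aR,7aR)-7a-({[tert-butyl(dimethyl)silyl]oxy}methyl)-2,2-dimethyl-3a,7a-dihydro-1,3-benzodioxol-5(4H)-one | C1=C[C@@]2(CO[Si](C)(C)C(C)(C)C)[C@H](OC(C)(C)O2)CC1=O | intermediate
9 | (3aR,7aR)-7a-({[tert-butyl(dimethyl)silyl]oxy}methyl)-6-iodo-2,2-dimethyl-3a,7a-dihydro-1,3-benzodioxol-5(4H)-one | IC1=C[C@@]2(CO[Si](C)(C)C(C)(C)C)[C@H](OC(C)(C)O2)CC1=O | intermediate
10 | (S)-3-bromo-2-methylpropan-1-ol | BrC[C@@H](C)CO | starting material
11 | (R)-2-methylhexan-1-ol | CCCC[C@@H](C)CO | intermediate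
12 | (R)-2-methylhexanal | CCCC[C@@H](C)C=O | intermediate (not isolated)
13 | (2E,4R)-2,4-dimethyloct-2-enal | CCCC[C@@H](C)/C=C(C)/C=O | intermediate
14 | (2E,4E,6R)-4,6-dimethyldeca-2,4-dienamide | CCCC[C@@H](C)/C=C(C)/C=C/C(N)=O | intermediate
15 | (2E,4E,6R)-N-[(3aR,7aR)-7a-({[tert-butyl(dimethyl)silyl]oxy}methyl)-2,2-dimethyl-5-oxo-3a,4,5,7a-tetrahydro-1,3-benzodioxol-6-yl]-4,6-dimethyldeca-2,4-dienamide | CCCC[C@@H](C)/C=C(C)/C=C/C(=O)NC1=C[C@@]2(CO[Si](C)(C)C(C)(C)C)[C@H](OC(C)(C)O2)CC1=O | intermediate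
16 | (2E,4E,6R)-N-[(3aR,7aR)-7a-(hydroxymethyl)-2,2-dimethyl-5-oxo-3a,4,5,7a-tetrahydro-1,3-benzodioxol-6-yl]-4,6-dimethyldeca-2,4-dienamide | CCCC[C@@H](C)/C=C(C)/C=C/C(=O)NC1=C[C@@]2(CO)[C@H](OC(C)(C)O2)CC1=O | intermediate
17 | (2E,4E,6R)-N-[(3aR,7aS)-7a-formyl-2,2-dimethyl-5-oxo-3a,4,5,7a-tetrahydro-1,3-benzodioxol-6-yl]-4,6-dimethyldeca-2,4-dienamide | CCCC[C@@H](C)/C=C(C)/C=C/C(=O)NC1=C[C@@]2(C=O)[C@H](OC(C)(C)O2)CC1=O | intermediate
18 | (2E,4E,6R)-N-{(3aR,7aR)-7a-[(E)-2-iodoethenyl]-2,2-dimethyl-5-oxo-3a,4,5,7a-tetrahydro-1,3-benzodioxol-6-yl}-4,6-dimethyldeca-2,4-dienamide | CCCC[C@@H](C)/C=C(C)/C=C/C(=O)NC1=C[C@@]2(/C=C/I)[C@H](OC(C)(C)O2)CC1=O | intermediate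
19 | (2E,4E,6R)-N-{(3R,4R)-3,4-dihydroxy-3-[(E)-2-iodoethenyl]-6-oxocyclohex-1-en-1-yl}-4,6-dimethyldeca-2,4-dienamide | CCCC[C@@H](C)/C=C(C)/C=C/C(=O)NC1=C[C@@](O)(/C=C/I)[C@H](O)CC1=O | intermediate
20 | prop-2-yn-1-ol | C#CCO | starting material
21 | (E)-3-(tributylstannyl)prop-2-en-1-ol | CCCC[Sn](CCCC)(CCCC)/C=C/CO | intermediate
22 | (E)-3-(tributylstannyl)prop-2-enal | CCCC[Sn](CCCC)(CCCC)/C=C/C=O | intermediate (not isolated)
23 | ethyl (2E,4E)-5-(tributylstannyl)penta-2,4-dienoate | CCCC[Sn](CCCC)(CCCC)/C=C/C=C/C(=O)OCC | intermediate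
24 | (2E,4E)-5-(tributylstannyl)penta-2,4-dienoic acid | CCCC[Sn](CCCC)(CCCC)/C=C/C=C/C(=O)O | intermediate
25 | cyclopentane-1,3-dione | O=C1CCC(=O)C1 | starting material
26 | 2-(hydroxyimino)cyclopentane-1,3-dione | O=C1CCC(=O)C1=NO | intermediate
27 | 2-amino-3-hydroxycyclopent-2-en-1-one hydrochloride | Cl.NC1=C(O)CCC1=O | intermediate
28 | (2E,4E)-5-(tributylstannyl)penta-2,4-dienoyl chloride | CCCC[Sn](CCCC)(CCCC)/C=C/C=C/C(Cl)=O | intermediate (not isolated)
29 | (2E,4E)-N-(2-hydroxy-5-oxocyclopent-1-en-1-yl)-5-(tributylstannyl)penta-2,4-dienamide | CCCC[Sn](CCCC)(CCCC)/C=C/C=C/C(=O)NC1=C(O)CCC1=O | intermediate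
30 | (2E,4E,6R)-N-[(3S,4R)-3,4-dihydroxy-3-{(1E,3E,5E)-7-[(2-hydroxy-5-oxocyclopent-1-en-1-yl)amino]-7-oxohepta-1,3,5-trien-1-yl}-6-oxocyclohex-1-en-1-yl]-4,6-dimethyldeca-2,4-dienamide | CCCC[C@@H](C)/C=C(C)/C=C/C(=O)NC1=C[C@@](O)(/C=C/C=C/C=C/C(=O)NC2=C(O)CCC2=O)[C@H](O)CC1=O | target

**Counts and risks**

Total step count: 22. Longest linear sequence: 13 steps (steps 1–7, 11–15 and 22).

Steps most likely to fail:

Step 5. The two cis-disubstituted ring alkenes may be reduced at similar rates and reduction may run on to the saturated ring, so the mono-ene would form with poor site selectivity. The fallback sets out from 6 and returns at 8, bypassing steps 5 and 6. Osmium-catalysed dihydroxylation (OsO4 cat., N-methylmorpholine N-oxide, acetone/water) responds more strongly than diimide to the steric difference between the alkenes and should attack C6=C1 on the face opposite the acetonide, giving (3aR,4S,5S,7aR)-7a-({[tert-butyl(dimethyl)silyl]oxy}methyl)-2,2-dimethyl-3a,4,5,7a-tetrahydro-1,3-benzodioxole-4,5-diol F1. MnO2 in CH2Cl2 should oxidise only the allylic C1 hydroxyl to (3aR,4R,7aR)-7a-({[tert-butyl(dimethyl)silyl]oxy}methyl)-4-hydroxy-2,2-dimethyl-3a,7a-dihydro-1,3-benzodioxol-5(4H)-one F2. Acetylation (Ac2O, pyridine, DMAP) would give (3aR,4R,7aR)-7a-({[tert-butyl(dimethyl)silyl]oxy}methyl)-2,2-dimethyl-5-oxo-3a,4,5,7a-tetrahydro-1,3-benzodioxol-4-yl acetate F3, and samarium diiodide (SmI2, THF/MeOH, −78 °C) should cleave the α-acetoxy group reductively to give enone 8.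

Step 14. The iodo-dichromium reagent may add only sluggishly to the neopentyl, α-oxygenated aldehyde while the excess divalent chromium reduces the amido-enone or the new iodoalkene. The fallback sets out from 17 and returns at 18. Seyferth–Gilbert homologation with dimethyl (1-diazo-2-oxopropyl)phosphonate (K2CO3, MeOH, 0 °C) would give (2E,4E,6R)-N-[(3aR,7aR)-7a-ethynyl-2,2-dimethyl-5-oxo-3a,4,5,7a-tetrahydro-1,3-benzodioxol-6-yl]-4,6-dimethyldeca-2,4-dienamide F4. Palladium-catalysed syn hydrostannation (Bu3SnH, PdCl2(PPh3)2 cat., THF, 0 °C), which places tin at the terminus away from the quaternary centre, would give (2E,4E,6R)-N-{(3aR,7aR)-2,2-dimethyl-5-oxo-7a-[(E)-2-(tributylstannyl)ethenyl]-3a,4,5,7a-tetrahydro-1,3-benzodioxol-6-yl}-4,6-dimethyldeca-2,4-dienamide F5. Iododestannylation (I2, CH2Cl2, 0 °C) with retention of geometry would give 18.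

Step 15. Under acid the C4–O bond, now allylic to the iodoalkene, may ionise, or the freed C5 hydroxyl may be lost by β-elimination from the ketone, so dehydration and aromatisation could compete with clean diol release. The fallback sets out from 16, where C4 still carries only a hydroxymethyl group, and returns at 19. Acetonide hydrolysis at that stage (aqueous AcOH, rt) would give (2E,4E,6R)-N-[(3R,4R)-3,4-dihydroxy-3-(hydroxymethyl)-6-oxocyclohex-1-en-1-yl]-4,6-dimethyldeca-2,4-dienamide F6. Chemoselective aerobic oxidation of the primary alcohol (Cu(MeCN)4OTf, 2,2′-bipyridine, TEMPO, N-methylimidazole, air, MeCN, rt) would give (2E,4E,6R)-N-[(3S,4R)-3-formyl-3,4-dihydroxy-6-oxocyclohex-1-en-1-yl]-4,6-dimethyldeca-2,4-dienamide F7. Takai olefination on the unprotected diol (CrCl2 in larger excess, CHI3, THF/1,4-dioxane) would give 19.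

**Further compounds**

F1 | step 5 | (3aR,4S,5S,7aR)-7a-({[tert-butyl(dimethyl)silyl]oxy}methyl)-2,2-dimethyl-3a,4,5,7a-tetrahydro-1,3-benzodioxole-4,5-diol | C1=C[C@@]2(CO[Si](C)(C)C(C)(C)C)[C@H](OC(C)(C)O2)[C@@H](O)[C@H]1O
F2 | step 5 | (3aR,4R,7aR)-7a-({[tert-butyl(dimethyl)silyl]oxy}methyl)-4-hydroxy-2,2-dimethyl-3a,7a-dihydro-1,3-benzodioxol-5(4H)-one | C1=C[C@@]2(CO[Si](C)(C)C(C)(C)C)[C@H](OC(C)(C)O2)[C@@H](O)C1=O
F3 | step 5 | (3aR,4R,7aR)-7a-({[tert-butyl(dimethyl)silyl]oxy}methyl)-2,2-dimethyl-5-oxo-3a,4,5,7a-tetrahydro-1,3-benzodioxol-4-yl acetate | C1=C[C@@]2(CO[Si](C)(C)C(C)(C)C)[C@H](OC(C)(C)O2)[C@@H](OC(C)=O)C1=O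
F4 | step 14 | (2E,4E,6R)-N-[(3aR,7aR)-7a-ethynyl-2,2-dimethyl-5-oxo-3a,4,5,7a-tetrahydro-1,3-benzodioxol-6-yl]-4,6-dimethyldeca-2,4-dienamide | CCCC[C@@H](C)/C=C(C)/C=C/C(=O)NC1=C[C@@]2(C#C)[C@H](OC(C)(C)O2)CC1=O
F5 | step 14 | (2E,4E,6R)-N-{(3aR,7aR)-2,2-dimethyl-5-oxo-7a-[(E)-2-(tributylstannyl)ethenyl]-3a,4,5,7a-tetrahydro-1,3-benzodioxol-6-yl}-4,6-dimethyldeca-2,4-dienamide | CCCC[C@@H](C)/C=C(C)/C=C/C(=O)NC1=C[C@@]2(/C=C/[Sn](CCCC)(CCCC)CCCC)[C@H](OC(C)(C)O2)CC1=O
F6 | step 15 | (2E,4E,6R)-N-[(3R,4R)-3,4-dihydroxy-3-(hydroxymethyl)-6-oxocyclohex-1-en-1-yl]-4,6-dimethyldeca-2,4-dienamide | CCCC[C@@H](C)/C=C(C)/C=C/C(=O)NC1=C[C@@](O)(CO)[C@H](O)CC1=O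
F7 | step 15 | (2E,4E,6R)-N-[(3S,4R)-3-formyl-3,4-dihydroxy-6-oxocyclohex-1-en-1-yl]-4,6-dimethyldeca-2,4-dienamide | CCCC[C@@H](C)/C=C(C)/C=C/C(=O)NC1=C[C@@](O)(C=O)[C@H](O)CC1=O
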